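**Retrosynthetic overview**

1. Carotenoid numbering is used (ring: C1 = CMe2, C2 and C3 = CH2, C4 = CH=, C5 = CMe=, C6 = stereocentre). Wittig disconnections at C11=C12 and C11′=C12′ give the (6R)-ε-C15 phosphonium salt 20, the C10 trienedial 23 and farnesyl phosphonium salt 22.
2. Salt 20 comes from (R)-α-ionone 18, and 18 from cross-metathesis of the (6R)-vinylcyclohexene 16 with methyl vinyl ketone.
3. The C6 configuration and the C4=C5 position come from an allylic diazene rearrangement (1,3-chirality transfer C4 to C6) of the (S)-allylic alcohol 12, made by Corey–Bakshi–Shibata reduction of enone 11.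
4. The six-membered ring is made in step 4 from cyclobutenone 9 and ethylene. The enabling feature is the unsubstituted C2H2–C3H2 edge of the cyclohexene ring, flanked by quaternary C1 and by C4, which leaves C4–C5–C6–C1 as a four-carbon unit that can be pre-assembled as a strained cyclobutenone with C4 as the carbonyl carbon.
5. Ring order: the four-membered ring first (ketene–ynol ether [2+2], step 2), then its (4+2) expansion to the cyclohexene ring (step 4); no other ring is formed.

Key step: step 4

Remark: 1, 4, 7, 10, 13, 17, 21 and 23 are taken as commercially available, and the Z isomers formed at the new double bonds in the two Wittig steps are assumed to equilibrate to the all-E polyene as is usual for carotenoids.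

**Route**

Step 1
Reactants: 1 ethoxyacetylene
Product: 3 1-ethoxyprop-1-yne, via lithium ethoxyacetylide 2 (not isolated)
Conditions: n-BuLi, THF, −78 °C; then MeI, DMPU, −78 °C to rt
Reagents that add atoms: iodomethane, CI
Why: Deprotonation of the terminal alkyne and SN2 methylation of the lithium acetylide (acetylide alkylation) should give the internal ynol ether; no stereocentre is involved.

Step 2
Reactants: 3 1-ethoxyprop-1-yne; 4 isobutyryl chloride
Product: 6 3-ethoxy-2,4,4-trimethylcyclobut-2-en-1-one, via dimethylketene 5 (not isolated)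
Conditions: Et3N, MeCN, 0 °C to 50 °C (4 added slowly)
Reagents that add atoms: none
Why: Dehydrochlorination of 4 gives dimethylketene 5, which should undergo the ketene–ynol ether [2+2] cycloaddition with the nucleophilic methyl-bearing alkyne carbon of 3 bonding to the ketene carbonyl carbon, so that OEt ends up on the ring carbon next to CMe2; no stereocentre is formed.

Step 3
Reactants: 6 3-ethoxy-2,4,4-trimethylcyclobut-2-en-1-one; 7 vinylmagnesium bromide
Product: 9 2,4,4-trimethyl-3-vinylcyclobut-2-en-1-one, via tertiary cyclobutenol 8 (not isolated)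
Conditions: THF, −78 °C to 0 °C; then 1 M HCl, 0 °C to rt
Reagents that add atoms: water, O
Why: 1,2-Addition of the Grignard reagent to the strained vinylogous-ester carbonyl and acid-induced allylic transposition with hydrolysis of the enol ether (Stork–Danheiser transposition) should give the 3-vinylcyclobutenone, in which, because CMe2 bridges both ends of the enone unit, the vinyl-bearing carbon again lies next to CMe2; the carbinol stereocentre of 8 is lost.

Step 4
Reactants: 9 2,4,4-trimethyl-3-vinylcyclobut-2-en-1-one; 10 ethylene
Product: 11 2,4,4-trimethyl-3-vinylcyclohex-2-en-1-one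
Conditions: [Rh(CO)2Cl]2 (5 mol %), P(C6F5)3 (12 mol %), ethylene (30 atm), toluene, 90 °C
Reagents that add atoms: none
Why: Proposed new method: monovalent rhodium should insert into the strained acyl–C(sp3) bond C4–C1 of 9 (the bond that also opens thermally to the vinylketene) to give a rhodacyclopentenone (η4-vinylketene complex); ethylene then inserts into the Rh–acyl bond (new C3–C4 bond), and the seven-membered rhodacycle, whose Rh–C1 end is part of an η3-allyl, closes by C–C reductive elimination at C1 (new C1–C2 bond, quaternary carbon). The closest known reactions are the rhodium-catalysed "cut-and-sew" carboacylation of alkenes with cyclobutanones and benzocyclobutenones, the rhodium-catalysed coupling of cyclobutenones with norbornene to cyclohexenones and the nickel-catalysed (4+2) coupling of cyclobutenones with alkynes; new here is an unstrained alkene with β-hydrogens in the intermolecular mode. The six-membered ring is closed by reductive elimination from the seven-membered metallacycle, a formal (4+2) expansion of the four-membered ring by C2H4. No stereocentre is created, since C6 stays sp2 and is set later by chirality transfer from C4. The step needs cleavage of the acyl–C(sp3) and not the acyl–C(sp2) bond (secured by strain release towards the conjugated, allyl-stabilised metallacycle), insertion instead of decarbonylation (CO ligands on rhodium, high ethylene pressure) and reductive elimination faster than β-hydride elimination (allyl-type Rh–C1 bond; closure at the other allyl end would give a four-membered ring).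

Step 5
Reactants: 11 2,4,4-trimethyl-3-vinylcyclohex-2-en-1-one
Product: 12 (1S)-2,4,4-trimethyl-3-vinylcyclohex-2-en-1-ol
Conditions: (R)-2-methyl-CBS-oxazaborolidine (20 mol %), catecholborane, toluene, −78 °C; aq NaOH work-up
Reagents that add atoms: none
Why: Corey–Bakshi–Shibata reduction: the (R)-oxazaborolidine should bind the carbonyl oxygen anti to the larger C(Me)=C arm and deliver hydride to the face that gives the (S)-carbinol, and catecholborane at −78 °C should leave the vinyl group untouched.

Step 6
Reactants: 12 (1S)-2,4,4-trimethyl-3-vinylcyclohex-2-en-1-ol; 13 2-nitrobenzenesulfonylhydrazide (NBSH)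
Product: 16 (6R)-6-ethenyl-1,5,5-trimethylcyclohex-1-ene, via Mitsunobu sulfonylhydrazine 14 (not isolated), via allylic diazene 15 (not isolated)
Conditions: PPh3, DEAD, N-methylmorpholine, −30 °C; then 23 °C
Reagents that add atoms: none
Why: Reductive 1,3-transposition through an allylic diazene: Mitsunobu displacement with inversion gives 14, loss of 2-nitrobenzenesulfinic acid gives diazene 15, and its retro-ene loss of N2 should deliver hydrogen to C6 on the face that carried nitrogen, which moves the double bond to C4=C5 and sets (6R) by chirality transfer from C4.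

Step 7
Reactants: 16 (6R)-6-ethenyl-1,5,5-trimethylcyclohex-1-ene; 17 methyl vinyl ketone
Product: 18 (R)-α-ionone
Conditions: second-generation Hoveyda–Grubbs catalyst, RuCl2(H2IMes)(=CH-2-(i-PrO)C6H4) (5 mol %), 1,4-benzoquinone (10 mol %), 17 (5 equiv), CH2Cl2, 40 °C
Reagents that add atoms: none
Why: Olefin cross-metathesis of a monosubstituted alkene with an electron-poor vinyl ketone should give the E-enone selectively, the trisubstituted ring alkene being inert and benzoquinone suppressing hydride-induced migration towards the doubly allylic C6–H, so that C6 is untouched.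

Step 8
Reactants: 18 (R)-α-ionone; 7 vinylmagnesium bromide
Product: 19 (1E)-3-methyl-1-[(1R)-2,6,6-trimethylcyclohex-2-en-1-yl]penta-1,4-dien-3-ol
Conditions: THF, −20 °C to 0 °C; then sat. aq NH4Cl
Reagents that add atoms: none
Why: Grignard 1,2-addition to the enone carbonyl (the classical vinyl-ionol synthesis) should occur without touching C6; the new carbinol centre forms as both epimers, which is irrelevant because it becomes sp2 in step 9.

Step 9
Reactants: 19 (1E)-3-methyl-1-[(1R)-2,6,6-trimethylcyclohex-2-en-1-yl]penta-1,4-dien-3-ol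
Product: 20 [(2E,4E)-3-methyl-5-[(1R)-2,6,6-trimethylcyclohex-2-en-1-yl]penta-2,4-dien-1-yl]triphenylphosphonium bromide
Conditions: Ph3P·HBr, MeOH, 0 °C to rt
Reagents that add atoms: triphenylphosphine hydrobromide, [Br-].[PH+](c1ccccc1)(c1ccccc1)c1ccccc1
Why: Acid-induced ionisation of the tertiary bis-allylic alcohol and capture of the pentadienyl cation by PPh3 at its unsubstituted terminus (SN1′ formation of an allylic Wittig salt) should give mainly the 2E,4E salt; C6 is not involved.

Step 10
Reactants: 21 (2E,6E)-farnesyl bromide
Product: 22 (2E,6E)-farnesyltriphenylphosphonium bromide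
Conditions: PPh3, toluene, rt
Reagents that add atoms: triphenylphosphine, c1ccc(cc1)P(c1ccccc1)c1ccccc1
Why: SN2 quaternisation of the primary allylic bromide by PPh3 should proceed with retention of both E double bonds.

Step 11
Reactants: 22 (2E,6E)-farnesyltriphenylphosphonium bromide; 23 (2E,4E,6E)-2,7-dimethylocta-2,4,6-trienedial
Product: 25 (2E,4E,6E,8E,10E,14E)-2,7,11,15,19-pentamethylicosa-2,4,6,8,10,14,18-heptaenal, via farnesylidenetriphenylphosphorane 24 (not isolated)
Conditions: n-BuLi, THF, −78 °C; ylide added to 23 (3 equiv), −78 °C to rt; then I2 (cat.), hexane, rt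
Reagents that add atoms: none
Why: Wittig olefination of the allylic ylide with the dialdehyde kept in excess (inverse addition) should stop at mono-olefination, and iodine-catalysed equilibration should convert the E/Z mixture at the new C11′=C12′ bond into the E isomer.

Step 12
Reactants: 20 [(2E,4E)-3-methyl-5-[(1R)-2,6,6-trimethylcyclohex-2-en-1-yl]penta-2,4-dien-1-yl]triphenylphosphonium bromide; 25 (2E,4E,6E,8E,10E,14E)-2,7,11,15,19-pentamethylicosa-2,4,6,8,10,14,18-heptaenal
Product: 27 (6R)-7′,8′-dihydro-ε,ψ-carotene (target), via C15 dienylidenephosphorane 26 (not isolated)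
Conditions: NaOMe, MeOH/CH2Cl2, 0 °C to rt; then heptane, reflux
Reagents that add atoms: none
Why: Wittig olefination forms C11=C12 under mild methoxide conditions that should not deprotonate C6–H, and the sterically strained 11Z isomer should isomerise thermally to the all-E target.

**Compound list**

1 | ethoxyacetylene | C#COCC | starting material
2 | lithium ethoxyacetylide (not isolated) | [Li]C#COCC | intermediate
3 | 1-ethoxyprop-1-yne | CC#COCC | intermediate
4 | isobutyryl chloride | CC(C)C(=O)Cl | starting material
5 | dimethylketene (not isolated) | CC(C)=C=O | intermediate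
6 | 3-ethoxy-2,4,4-trimethylcyclobut-2-en-1-one | CCOC1=C(C)C(=O)C1(C)C | intermediate
7 | vinylmagnesium bromide | C=C[Mg]Br | starting material
8 | 3-ethoxy-2,4,4-trimethyl-1-vinylcyclobut-2-en-1-ol (racemic, not isolated) | CCOC1=C(C)C(O)(C=C)C1(C)C | intermediate
9 | 2,4,4-trimethyl-3-vinylcyclobut-2-en-1-one | C=CC1=C(C)C(=O)C1(C)C | intermediate
10 | ethylene | C=C | starting material
11 | 2,4,4-trimethyl-3-vinylcyclohex-2-en-1-one | C=CC1=C(C)C(=O)CCC1(C)C | intermediate
12 | (1S)-2,4,4-trimethyl-3-vinylcyclohex-2-en-1-ol | O[C@H]1CCC(C)(C)C(C=C)=C1C | intermediate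
13 | 2-nitrobenzenesulfonylhydrazide (NBSH) | NNS(=O)(=O)c1ccccc1[N+](=O)[O-] | starting material
14 | N-[(1R)-2,4,4-trimethyl-3-vinylcyclohex-2-en-1-yl]-2-nitrobenzenesulfonohydrazide (not isolated) | NN([C@@H]1CCC(C)(C)C(C=C)=C1C)S(=O)(=O)c1ccccc1[N+](=O)[O-] | intermediate
15 | [(1R)-2,4,4-trimethyl-3-vinylcyclohex-2-en-1-yl]diazene (not isolated) | N=N[C@@H]1CCC(C)(C)C(C=C)=C1C | intermediate
16 | (6R)-6-ethenyl-1,5,5-trimethylcyclohex-1-ene | C=C[C@H]1C(C)=CCCC1(C)C | intermediate
17 | methyl vinyl ketone | CC(=O)C=C | starting material
18 | (R)-α-ionone, (3E)-4-[(1R)-2,6,6-trimethylcyclohex-2-en-1-yl]but-3-en-2-one | CC(=O)/C=C/[C@H]1C(C)=CCCC1(C)C | intermediate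
19 | (1E)-3-methyl-1-[(1R)-2,6,6-trimethylcyclohex-2-en-1-yl]penta-1,4-dien-3-ol (both C3 epimers) | C=CC(C)(O)/C=C/[C@H]1C(C)=CCCC1(C)C | intermediate
20 | [(2E,4E)-3-methyl-5-[(1R)-2,6,6-trimethylcyclohex-2-en-1-yl]penta-2,4-dien-1-yl]triphenylphosphonium bromide | C/C(=C\C[P+](c1ccccc1)(c1ccccc1)c1ccccc1)/C=C/[C@H]1C(C)=CCCC1(C)C.[Br-] | intermediate
21 | (2E,6E)-farnesyl bromide | CC(C)=CCC/C(C)=C/CC/C(C)=C/CBr | starting material
22 | (2E,6E)-farnesyltriphenylphosphonium bromide | CC(C)=CCC/C(C)=C/CC/C(C)=C/C[P+](c1ccccc1)(c1ccccc1)c1ccccc1.[Br-] | intermediate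
23 | (2E,4E,6E)-2,7-dimethylocta-2,4,6-trienedial | O=C/C(C)=C/C=C/C=C(C)/C=O | starting material
24 | (2E,6E)-farnesylidenetriphenylphosphorane (not isolated) | CC(C)=CCC/C(C)=C/CC/C(C)=C/C=P(c1ccccc1)(c1ccccc1)c1ccccc1 | intermediate
25 | (2E,4E,6E,8E,10E,14E)-2,7,11,15,19-pentamethylicosa-2,4,6,8,10,14,18-heptaenal | CC(C)=CCC/C(C)=C/CC/C(C)=C/C=C/C(C)=C/C=C/C=C(C)/C=O | intermediate
26 | [(2E,4E)-3-methyl-5-[(1R)-2,6,6-trimethylcyclohex-2-en-1-yl]penta-2,4-dien-1-ylidene]triphenylphosphorane (not isolated) | C/C(=C\C=P(c1ccccc1)(c1ccccc1)c1ccccc1)/C=C/[C@H]1C(C)=CCCC1(C)C | intermediate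
27 | (6R)-7′,8′-dihydro-ε,ψ-carotene | CC(C)=CCC/C(C)=C/CC/C(C)=C/C=C/C(C)=C/C=C/C=C(C)/C=C/C=C(C)/C=C/[C@H]1C(C)=CCCC1(C)C | target

**Summary**

Total step count: 12. Longest linear sequence: 10 steps (steps 1 to 9, then step 12).

Steps most likely to fail:

Step 4 (proposed method). The ethylene-inserted rhodacycle may undergo β-hydride elimination or decarbonylation faster than the C–C reductive elimination that has to build the quaternary carbon, or the thermally opened vinylketene may be consumed by hydrogen shift and oligomerisation. The fallback uses known chemistry on a preformed six-membered ring instead of a ring expansion; it sets out from 7 and comes back at 11. Commercial 3-ethoxy-2-methylcyclohex-2-en-1-one F1 would be methylated twice at C6 (LiN(i-Pr)2, MeI, THF, −78 °C, two cycles) via 3-ethoxy-2,6-dimethylcyclohex-2-en-1-one F2 to 3-ethoxy-2,6,6-trimethylcyclohex-2-en-1-one F3. 1,2-Addition of 7 should give 3-ethoxy-2,6,6-trimethyl-1-vinylcyclohex-2-en-1-ol F4, and 1 M HCl (Stork–Danheiser transposition) should deliver 11.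

Step 6. The Mitsunobu displacement at the hindered dienyl carbinol may be diverted to elimination or to attack at the remote diene terminus, which would erode the chirality transfer. The fallback replaces the sigmatropic diazene by hydride delivery from palladium; it sets out from 12 and comes back at 16. Formylation (HCO2H, Ac2O, pyridine) should give (1S)-2,4,4-trimethyl-3-vinylcyclohex-2-en-1-yl formate F5. With Pd(OAc)2 and n-Bu3P in dioxane at reflux, zerovalent palladium should ionise F5 anti to the formate, CO2 should be lost, and hydride should pass from palladium to the more substituted allyl terminus C6, which is the same face as in step 6.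

Step 7. Metathesis at the vinyl group next to the quaternary carbon may be so slow that ruthenium hydride-induced double-bond migration and homodimerisation of the enone take over. The fallback replaces metathesis by cycloaddition and fragmentation; it sets out from 16 and comes back at 18. Acetonitrile oxide F6 (from nitroethane, PhNCO and catalytic Et3N) should add only to the monosubstituted alkene to give 3-methyl-5-[(1R)-2,6,6-trimethylcyclohex-2-en-1-yl]-4,5-dihydro-1,2-oxazole F7. N–O cleavage with Mo(CO)6 in wet MeCN should give 4-hydroxy-4-[(1R)-2,6,6-trimethylcyclohex-2-en-1-yl]butan-2-one F8. MsCl and Et3N should then convert F8, through 3-oxo-1-[(1R)-2,6,6-trimethylcyclohex-2-en-1-yl]butyl methanesulfonate F9 and E1cB elimination, into 18.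

Further compounds
F1 | step 4 | 3-ethoxy-2-methylcyclohex-2-en-1-one | CCOC1=C(C)C(=O)CCC1
F2 | step 4 | 3-ethoxy-2,6-dimethylcyclohex-2-en-1-one (racemic) | CCOC1=C(C)C(=O)C(C)CC1
F3 | step 4 | 3-ethoxy-2,6,6-trimethylcyclohex-2-en-1-one | CCOC1=C(C)C(=O)C(C)(C)CC1
F4 | step 4 | 3-ethoxy-2,6,6-trimethyl-1-vinylcyclohex-2-en-1-ol (racemic) | CCOC1=C(C)C(O)(C=C)C(C)(C)CC1
F5 | step 6 | (1S)-2,4,4-trimethyl-3-vinylcyclohex-2-en-1-yl formate | O=CO[C@H]1CCC(C)(C)C(C=C)=C1C
F6 | step 7 | acetonitrile oxide | CC#[N+][O-]
F7 | step 7 | 3-methyl-5-[(1R)-2,6,6-trimethylcyclohex-2-en-1-yl]-4,5-dihydro-1,2-oxazole (both C5 epimers) | CC1=NOC(C1)[C@H]2C(C)=CCCC2(C)C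
F8 | step 7 | 4-hydroxy-4-[(1R)-2,6,6-trimethylcyclohex-2-en-1-yl]butan-2-one (both carbinol epimers) | CC(=O)CC(O)[C@H]1C(C)=CCCC1(C)C
F9 | step 7 | 3-oxo-1-[(1R)-2,6,6-trimethylcyclohex-2-en-1-yl]butyl methanesulfonate | CC(=O)CC(OS(C)(=O)=O)[C@H]1C(C)=CCCC1(C)C
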